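The six-membered ring B (C3a–C4–C5–C6–C7–C7a) is a linearly conjugated cyclohexa-2,4-dienone, the valence isomer of a dienylketene. Its C7 methoxy group next to the C6 carbonyl is the signature of a methoxycarbene that has taken up CO. The route therefore rests on the C5–C6 disconnection. Visible-light carbonylation of a chromium dienyl(methoxy)carbene creates C6 as a ketene carbon. A 6π-electrocyclisation onto the fully substituted enol-ether carbon C5 then closes ring B, sets the C5 quaternary centre and delivers the heat-sensitive target directly. The precursor is a monocyclic, enantiopure trans-2-aryl-3-methyl-2,3-dihydrofuran (ring A) carrying the carbene at C7a and a (Z)-2-methoxypenta-1,4-dienyl chain at C3a.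

Key step: step 9

Remark: in the explanations the benzofuran numbering of the target (O1, C2, C3, C3a, C4, C5, C6, C7, C7a) is also used for the corresponding atoms of all precursors. Compound names carry their own locants.

Step 1
Reactants: 1 (R)-but-3-yn-2-ol
Product: 2 (R)-but-3-yn-2-yl methanesulfonate
Conditions: MsCl, Et3N, CH2Cl2, −78 → 0 °C
Reagents that add atoms: methanesulfonyl chloride, CS(=O)(=O)Cl
Why: Mesylation takes place at oxygen only, so the C–O bond and the (R) configuration stay untouched.

Step 2
Reactants: 2 (R)-but-3-yn-2-yl methanesulfonate; 3 3,4,5-trimethoxybenzaldehyde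
Product: 5 (1S,2S)-2-methyl-1-(3,4,5-trimethoxyphenyl)but-3-yn-1-ol, via allenylzinc reagent 4 (not isolated)
Conditions: Pd(OAc)2 (cat.), PPh3 (cat.), Et2Zn, THF, −78 → −20 °C; 1 M HCl quench
Reagents that add atoms: none
Why: Marshall propargylation, in which zerovalent palladium displaces the mesylate anti (SN2′), Et2Zn transmetalates to the configurationally stable allenylzinc 4, and its cyclic SE2′ addition to the aldehyde transfers the axial chirality to C3 (net inversion, S) and sets C2 (S) in the anti relationship favoured by the cyclic transition state.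

Step 3
Reactants: 5 (1S,2S)-2-methyl-1-(3,4,5-trimethoxyphenyl)but-3-yn-1-ol
Product: 6 (2S,3S)-3-methyl-2-(3,4,5-trimethoxyphenyl)-2,3-dihydrofuran
Conditions: Mo(CO)6 (cat.), Et3N, Et2O, hν (350 nm), then 5, rt
Reagents that add atoms: none
Why: Molybdenum-catalysed alkynol cycloisomerisation, in which (Et3N)Mo(CO)5 converts the terminal alkyne into a vinylidene complex, the hydroxyl group adds to its electrophilic carbon (formal 5-endo closure of ring A) and protodemetalation gives the enol ether, so the anti alcohol becomes the trans ring without touching either stereocentre.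

Step 4
Reactants: 6 (2S,3S)-3-methyl-2-(3,4,5-trimethoxyphenyl)-2,3-dihydrofuran
Product: 7 (2S,3R)-4-iodo-3-methyl-2-(3,4,5-trimethoxyphenyl)-2,3-dihydrofuran
Conditions: NIS (1.0 equiv), AgNO3 (cat.), 4 Å MS, MeCN, dark, 25 → 60 °C
Reagents that add atoms: N-iodosuccinimide, O=C1CCC(=O)N1I
Why: Electrophilic iodination of an enol ether (iodonium attack at the nucleophilic carbon C3a, then loss of the C3a proton from the oxocarbenium ion), the reaction type used for 2-iodoglycals, in which the enol ether is far more nucleophilic than the trimethoxyphenyl ring and the change of the C3 descriptor is only a priority change.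

Step 5
Reactants: 7 (2S,3R)-4-iodo-3-methyl-2-(3,4,5-trimethoxyphenyl)-2,3-dihydrofuran
Product: 9 (2S,3R)-4-iodo-3-methyl-5-(tributylstannyl)-2-(3,4,5-trimethoxyphenyl)-2,3-dihydrofuran, via 5-lithiodihydrofuran 8 (not isolated)
Conditions: LDA, THF, −78 °C; Bu3SnCl, −78 °C → rt
Reagents that add atoms: tributyltin chloride, CCCC[Sn](Cl)(CCCC)CCCC
Why: Deprotonative metalation of a β-halo vinyl ether, since C7a–H is the only acidified C–H (geminal to O1, vicinal to iodine, as in the LDA lithiation of 3-bromofuran), elimination to a five-membered cycloalkyne is impossible, and the vinyllithium is trapped by stannylation.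

Step 6
Reactants: 9 (2S,3R)-4-iodo-3-methyl-5-(tributylstannyl)-2-(3,4,5-trimethoxyphenyl)-2,3-dihydrofuran; 10 chloroacetaldehyde dimethyl acetal
Product: 13 (2S,3S)-4-(methoxyethynyl)-3-methyl-5-(tributylstannyl)-2-(3,4,5-trimethoxyphenyl)-2,3-dihydrofuran, via lithium methoxyacetylide 11 (not isolated), via methoxyethynylzinc chloride 12 (not isolated)
Conditions: 10, LiNEt2 (from Et2NH + n-BuLi, 3 equiv), THF, −10 °C → rt; ZnCl2, 0 °C; then 9, Pd(PPh3)4 (cat.), THF, rt
Reagents that add atoms: none
Why: Two eliminations and a deprotonation of the chloroacetal give lithium methoxyacetylide, and in the Negishi alkynylation that follows zerovalent palladium inserts into the C–I bond and the alkynylzinc transmetalates much faster than a vinylstannane, so the tributylstannyl group survives.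

Step 7
Reactants: 13 (2S,3S)-4-(methoxyethynyl)-3-methyl-5-(tributylstannyl)-2-(3,4,5-trimethoxyphenyl)-2,3-dihydrofuran; 14 allylmagnesium bromide
Product: 16 (2S,3S)-4-[(1Z)-2-methoxypenta-1,4-dien-1-yl]-3-methyl-5-(tributylstannyl)-2-(3,4,5-trimethoxyphenyl)-2,3-dihydrofuran, via alkenylcopper adduct 15 (not isolated)
Conditions: allylMgBr + CuBr·SMe2 (1:1), Et2O/Me2S, −78 → −45 °C; 13, −45 → −30 °C; aq NH4Cl/NH3 (pH 9), −45 °C
Reagents that add atoms: none
Why: Normant-type syn-carbocupration of an alkynyl ether, in which the polarised triple bond takes the allyl group at the oxygen-bearing carbon C5 and copper at C4, and syn addition with retentive protonolysis places H cis to allyl and OMe cis to ring A, giving the (Z) enol ether, while the cold quench prevents loss of copper methoxide from the adduct.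

Step 8
Reactants: 16 (2S,3S)-4-[(1Z)-2-methoxypenta-1,4-dien-1-yl]-3-methyl-5-(tributylstannyl)-2-(3,4,5-trimethoxyphenyl)-2,3-dihydrofuran; 17 hexacarbonylchromium
Product: 20 pentacarbonyl{methoxy[(2S,3S)-4-[(1Z)-2-methoxypenta-1,4-dien-1-yl]-3-methyl-2-(3,4,5-trimethoxyphenyl)-2,3-dihydrofuran-5-yl]methylidene}chromium, via vinyllithium 18 (not isolated), via lithium acylchromate 19 (not isolated)
Conditions: n-BuLi, THF, −78 °C; Cr(CO)6, THF, −78 → 0 °C; MeOTf, CH2Cl2, −20 → 0 °C, dark
Reagents that add atoms: methyl trifluoromethanesulfonate, COS(=O)(=O)C(F)(F)F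
Why: Fischer carbene synthesis, in which tin–lithium exchange at −78 °C outruns deprotonation of the doubly allylic CH2 (held away from the carbanion by the (Z) geometry), the vinyllithium adds to a CO ligand of Cr(CO)6, and the hard electrophile MeOTf alkylates the acylchromate oxygen, so C7 and its methoxy oxygen come from CO and no stereocentre or alkene geometry is touched.

Step 9
Reactants: 20 pentacarbonyl{methoxy[(2S,3S)-4-[(1Z)-2-methoxypenta-1,4-dien-1-yl]-3-methyl-2-(3,4,5-trimethoxyphenyl)-2,3-dihydrofuran-5-yl]methylidene}chromium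
Product: 22 (2S,3S,5R)-5-allyl-5,7-dimethoxy-3-methyl-2-(3,4,5-trimethoxyphenyl)-3,5-dihydro-1-benzofuran-6(2H)-one, via dienylketene 21 (not isolated)
Conditions: hν (blue LED, 450 nm, or Hg lamp with a 400 nm cut-off filter), CO (1 atm, slow sparge), dry THF, −10 → 0 °C
Reagents that add atoms: carbon monoxide, [C-]#[O+]
Why: Excitation of the metal-to-ligand charge-transfer band drives insertion of a cis CO ligand into the Cr=C7 bond and gives the chromium-bound methoxy(dienyl)ketene 21, in which the ring A double bond C7a=C3a holds the ketene carbon C6 and the enol-ether carbon C5 cis to each other, so that thermal 6π-electrocyclisation, helped by the push of O1 through C7a=C3a–C4=C5 towards the electrophilic ketene, forms C5–C6. The closest known reactions are the photochemical benzannulation of chromium dienyl(alkoxy)carbene complexes to ortho-alkoxyphenols and the cyclohexadienone annulation, in which a fully substituted diene terminus stops the same closure at the cyclohexa-2,4-dienone because no tautomerisation is possible. Ring B is closed in a six-atom disrotatory electrocyclic mode, ring A being already present. The C5 centre is controlled by two elements: the (Z) enol-ether geometry places OMe inside and allyl outside, and allylic strain between the C3 methyl group and C4–H tilts C4–H towards the C3–H face, so C5 dips to the methyl face, C6 bonds to its opposite lobe, the inside OMe turns to the methyl face and the allyl group to the aryl face, which is the (5R) configuration. The closure has to outrun external capture of the ketene, cyclopropanation of the allyl group and reduction of the product by low-valent chromium, which the intramolecular s-cis geometry, the dry non-nucleophilic solvent and the CO atmosphere (chromium leaves as inert Cr(CO)6) should secure. Light above 400 nm and a temperature at or below 0 °C keep the dienone from photochemical re-opening and from Cope or retro-Claisen shift of the allyl group.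

Compound list
1 | (R)-but-3-yn-2-ol | C#C[C@@H](C)O | starting material
2 | (R)-but-3-yn-2-yl methanesulfonate | C#C[C@@H](C)OS(C)(=O)=O | intermediate
3 | 3,4,5-trimethoxybenzaldehyde | COc1cc(C=O)cc(OC)c1OC | starting material
4 | (P)-buta-1,2-dien-1-yl(ethyl)zinc | CC([H])=[C@@]=C([H])[Zn]CC | intermediate
5 | (1S,2S)-2-methyl-1-(3,4,5-trimethoxyphenyl)but-3-yn-1-ol | O[C@H](c1cc(OC)c(OC)c(OC)c1)[C@H](C#C)C | intermediate
6 | (2S,3S)-3-methyl-2-(3,4,5-trimethoxyphenyl)-2,3-dihydrofuran | C1=CO[C@H](c2cc(OC)c(OC)c(OC)c2)[C@H]1C | intermediate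
7 | (2S,3R)-4-iodo-3-methyl-2-(3,4,5-trimethoxyphenyl)-2,3-dihydrofuran | IC1=CO[C@H](c2cc(OC)c(OC)c(OC)c2)[C@H]1C | intermediate
8 | (2S,3R)-4-iodo-5-lithio-3-methyl-2-(3,4,5-trimethoxyphenyl)-2,3-dihydrofuran | IC1=C([Li])O[C@H](c2cc(OC)c(OC)c(OC)c2)[C@H]1C | intermediate
9 | (2S,3R)-4-iodo-3-methyl-5-(tributylstannyl)-2-(3,4,5-trimethoxyphenyl)-2,3-dihydrofuran | IC1=C([Sn](CCCC)(CCCC)CCCC)O[C@H](c2cc(OC)c(OC)c(OC)c2)[C@H]1C | intermediate
10 | chloroacetaldehyde dimethyl acetal | COC(CCl)OC | starting material
11 | lithium methoxyacetylide | [Li]C#COC | intermediate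
12 | methoxyethynylzinc chloride | COC#C[Zn]Cl | intermediate
13 | (2S,3S)-4-(methoxyethynyl)-3-methyl-5-(tributylstannyl)-2-(3,4,5-trimethoxyphenyl)-2,3-dihydrofuran | COC#CC1=C([Sn](CCCC)(CCCC)CCCC)O[C@H](c2cc(OC)c(OC)c(OC)c2)[C@H]1C | intermediate
14 | allylmagnesium bromide | C=CC[Mg]Br | starting material
15 | alkenylcopper adduct (Cu on C4, cis to allyl) | C=CC/C(OC)=C(\[Cu])C1=C([Sn](CCCC)(CCCC)CCCC)O[C@H](c2cc(OC)c(OC)c(OC)c2)[C@H]1C | intermediate
16 | (2S,3S)-4-[(1Z)-2-methoxypenta-1,4-dien-1-yl]-3-methyl-5-(tributylstannyl)-2-(3,4,5-trimethoxyphenyl)-2,3-dihydrofuran | C=CC/C(OC)=C/C1=C([Sn](CCCC)(CCCC)CCCC)O[C@H](c2cc(OC)c(OC)c(OC)c2)[C@H]1C | intermediate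
17 | hexacarbonylchromium | O=C=[Cr](=C=O)(=C=O)(=C=O)(=C=O)=C=O | starting material
18 | 5-lithio analogue of 16 (vinyllithium) | C=CC/C(OC)=C/C1=C([Li])O[C@H](c2cc(OC)c(OC)c(OC)c2)[C@H]1C | intermediate
19 | lithium acyl(pentacarbonyl)chromate from 18 | C=CC/C(OC)=C/C1=C(C(O[Li])=[Cr](=C=O)(=C=O)(=C=O)(=C=O)=C=O)O[C@H](c2cc(OC)c(OC)c(OC)c2)[C@H]1C | intermediate
20 | pentacarbonyl{methoxy[(2S,3S)-4-[(1Z)-2-methoxypenta-1,4-dien-1-yl]-3-methyl-2-(3,4,5-trimethoxyphenyl)-2,3-dihydrofuran-5-yl]methylidene}chromium (carbene complex of zerovalent chromium) | C=CC/C(OC)=C/C1=C(C(OC)=[Cr](=C=O)(=C=O)(=C=O)(=C=O)=C=O)O[C@H](c2cc(OC)c(OC)c(OC)c2)[C@H]1C | intermediate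
21 | 2-methoxy-2-[(2S,3S)-4-[(1Z)-2-methoxypenta-1,4-dien-1-yl]-3-methyl-2-(3,4,5-trimethoxyphenyl)-2,3-dihydrofuran-5-yl]ethenone (dienylketene) | C=CC/C(OC)=C/C1=C(C(OC)=C=O)O[C@H](c2cc(OC)c(OC)c(OC)c2)[C@H]1C | intermediate
22 | (2S,3S,5R)-5-allyl-5,7-dimethoxy-3-methyl-2-(3,4,5-trimethoxyphenyl)-3,5-dihydro-1-benzofuran-6(2H)-one | C=CC[C@@]1(OC)C=C2C(=C(OC)C1=O)O[C@H](c1cc(OC)c(OC)c(OC)c1)[C@H]2C | target

Total step count: 9. Longest linear sequence: 9 steps (1 → 22).

Steps most likely to fail

Step 9. Carbonyl insertion may be inefficient, low-valent chromium may strip the C5 methoxy group by reduction, or the closure may show poor facial selectivity under irradiation. The fallback generates the same ketene without metal, in the dark and at low temperature. It sets out from stannane 16. Tin–lithium exchange to 18, transmetalation with ZnCl2 and alkylation with methyl 2-chloro-2-methoxyacetate give methyl 2-methoxy-2-(dihydrofuran-5-yl)acetate F1, and both epimers at the new carbon serve. LiOH hydrolysis gives the carboxylic acid F2. Dehydration with 2-chloro-1-methylpyridinium iodide and Et3N in CH2Cl2 at −20 °C, the ketene generation used in Staudinger β-lactam syntheses, releases ketene 21. The route is rejoined there, and 21 closes to 22.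

Step 7. Allylcopper may add sluggishly or with reversed orientation, or the adduct may lose copper methoxide on warming. The fallback replaces carbometalation by carbonyl olefination. It sets out from iodide 9. Iodine–magnesium exchange (i-PrMgCl·LiCl, THF, −40 °C) and DMF give the 4-carbaldehyde F3. Commercial (methoxymethyl)triphenylphosphonium chloride is deprotonated (n-BuLi) and allylated with allyl bromide to give racemic (1-methoxybut-3-en-1-yl)triphenylphosphonium bromide F4. Wittig olefination of F3 with the ylide of F4 (KHMDS, THF, −78 °C) gives both enol-ether isomers. The (E) isomer F5 is removed by chromatography on base-washed silica, and the (Z) isomer is 16, where the route is rejoined.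

Step 5. Base-induced opening of ring A or migration of iodine may compete with deprotonation at C7a. The fallback changes the order of events and the type of metalation. It sets out from iodide 7. Negishi coupling with 12 under the conditions of step 6 gives (2S,3S)-4-(methoxyethynyl)-3-methyl-2-(3,4,5-trimethoxyphenyl)-2,3-dihydrofuran F6, which carries no iodine and no doubly allylic CH2. Classical α-lithiation of the cyclic vinyl ether with t-BuLi (THF, −78 → −30 °C) and quenching with Bu3SnCl give 13, where the route is rejoined.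

Further compounds
F1 | step 9 | methyl 2-methoxy-2-[(2S,3S)-4-[(1Z)-2-methoxypenta-1,4-dien-1-yl]-3-methyl-2-(3,4,5-trimethoxyphenyl)-2,3-dihydrofuran-5-yl]acetate (both epimers at the new carbon) | C=CC/C(OC)=C/C1=C(C(OC)C(=O)OC)O[C@H](c2cc(OC)c(OC)c(OC)c2)[C@H]1C
F2 | step 9 | 2-methoxy-2-[(2S,3S)-4-[(1Z)-2-methoxypenta-1,4-dien-1-yl]-3-methyl-2-(3,4,5-trimethoxyphenyl)-2,3-dihydrofuran-5-yl]acetic acid | C=CC/C(OC)=C/C1=C(C(OC)C(=O)O)O[C@H](c2cc(OC)c(OC)c(OC)c2)[C@H]1C
F3 | step 7 | (2S,3S)-3-methyl-5-(tributylstannyl)-2-(3,4,5-trimethoxyphenyl)-2,3-dihydrofuran-4-carbaldehyde | O=CC1=C([Sn](CCCC)(CCCC)CCCC)O[C@H](c2cc(OC)c(OC)c(OC)c2)[C@H]1C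
F4 | step 7 | (1-methoxybut-3-en-1-yl)triphenylphosphonium bromide (racemic) | C=CCC(OC)[P+](c1ccccc1)(c1ccccc1)c1ccccc1.[Br-]
F5 | step 7 | (2S,3S)-4-[(1E)-2-methoxypenta-1,4-dien-1-yl]-3-methyl-5-(tributylstannyl)-2-(3,4,5-trimethoxyphenyl)-2,3-dihydrofuran | C=CC/C(OC)=C\C1=C([Sn](CCCC)(CCCC)CCCC)O[C@H](c2cc(OC)c(OC)c(OC)c2)[C@H]1C
F6 | step 5 | (2S,3S)-4-(methoxyethynyl)-3-methyl-2-(3,4,5-trimethoxyphenyl)-2,3-dihydrofuran | COC#CC1=CO[C@H](c2cc(OC)c(OC)c(OC)c2)[C@H]1C
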